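**Retrosynthetic overview**
- The target is disconnected to a benzyl-type protected (S)-1-aryl-2-aryl-3-aroyl-1H-indene. One hydrogenation adds H2 anti to the existing aryl group, which sets the two remaining stereocentres all-cis, and removes every protecting group.
- The aroyl C–C bonds come from a palladium-catalysed carbonylative Stille coupling of an enantioenriched indenyl triflate, an arylstannane and CO.
- The triflate comes from an achiral 2,3-diarylindenone by a proposed copper hydride enantioselective 1,4-reduction with triflation of the enolate; this sets the first stereocentre.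
- The indenone five-membered ring (the only ring formed) is closed by a Larock annulation of a 2-bromobenzaldehyde with an unsymmetrical diarylacetylene.
- Both resorcinol-type rings come from resorcinol via iridium-catalysed C–H borylation/bromination; both 4-oxyphenyl rings from 4-bromophenol; the alkyne carbons from ethynyltrimethylsilane.

Assumption: the SMILES is read as (1R,2R,3R), with the aroyl group at C1, the 3,5-dihydroxyphenyl group at C2 and the 4-hydroxyphenyl group at C3 all on the same face of the indane; all phenols are carried as 4-methylbenzyl ethers.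

**Route**

Step 1
Reactants: 1 resorcinol
Product: 2 1,3-bis[(4-methylbenzyl)oxy]benzene
Conditions: 4-methylbenzyl chloride (2.2 equiv), K2CO3, KI (cat.), DMF, 60 °C
Reagents that add atoms: 4-methylbenzyl chloride, Cc1ccc(CCl)cc1
Why: Williamson etherification; the 4-methylbenzyl group is used because each of its ring C–H bonds is ortho to a substituent and so inert in the sterically governed borylation of step 2, while it is still cleaved by hydrogenolysis like benzyl.

Step 2
Reactants: 2 1,3-bis[(4-methylbenzyl)oxy]benzene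
Product: 4 1-bromo-3,5-bis[(4-methylbenzyl)oxy]benzene, via aryl pinacol boronate 3 (not isolated)
Conditions: [Ir(OMe)(cod)]2 (1.5 mol%), dtbpy (3 mol%), B2pin2 (1.1 equiv), THF, 80 °C; evaporate; CuBr2 (3 equiv), MeOH/H2O 1:1, 80 °C
Reagents that add atoms: CuBr2, [Cu+2].[Br-].[Br-]; bis(pinacolato)diboron, CC1(C)OB(OC1(C)C)B1OC(C)(C)C(C)(C)O1 (boron only in intermediate 3)
Why: Sterically controlled iridium-catalysed aromatic C–H borylation occurs only at C5, the one C–H with no ortho substituent, and CuBr2 then converts the boronate into the bromide in the same flask (ipso-bromodeboronation).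

Step 3
Reactants: 4 1-bromo-3,5-bis[(4-methylbenzyl)oxy]benzene
Product: 6 3,5-bis[(4-methylbenzyl)oxy]benzaldehyde, via aryllithium 5 (not isolated)
Conditions: n-BuLi (1.05 equiv), THF, −78 °C; DMF; aq. NH4Cl
Reagents that add atoms: N,N-dimethylformamide, CN(C)C=O; n-butyllithium, [Li]CCCC (lithium only in intermediate 5)
Why: Bromine–lithium exchange at −78 °C outruns ortho-lithiation and benzylic deprotonation, and DMF formylates the aryllithium (Bouveault formylation).

Step 4
Reactants: 6 3,5-bis[(4-methylbenzyl)oxy]benzaldehyde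
Product: 7 2-bromo-3,5-bis[(4-methylbenzyl)oxy]benzaldehyde
Conditions: NBS (1.05 equiv), MeCN, 0 °C to rt, dark
Reagents that add atoms: N-bromosuccinimide, BrN1C(=O)CCC1=O
Why: Electrophilic aromatic bromination goes to C2, which is ortho and para to the two ether oxygens, and avoids the doubly flanked C4, as known for the dimethoxy analogue.

Step 5
Reactants: 8 4-bromophenol
Product: 9 1-bromo-4-[(4-methylbenzyl)oxy]benzene
Conditions: 4-methylbenzyl chloride (1.1 equiv), K2CO3, KI (cat.), DMF, 60 °C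
Reagents that add atoms: 4-methylbenzyl chloride, Cc1ccc(CCl)cc1
Why: Williamson etherification of the phenol.

Step 6
Reactants: 9 1-bromo-4-[(4-methylbenzyl)oxy]benzene; 10 ethynyltrimethylsilane
Product: 11 trimethyl({4-[(4-methylbenzyl)oxy]phenyl}ethynyl)silane
Conditions: PdCl2(PhCN)2 (3 mol%), P(t-Bu)3·HBF4 (6 mol%), CuI (2 mol%), i-Pr2NH, dioxane, rt to 40 °C
Reagents that add atoms: none
Why: Sonogashira coupling; the bulky electron-rich phosphine allows oxidative addition of the electron-rich aryl bromide near room temperature.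

Step 7
Reactants: 11 trimethyl({4-[(4-methylbenzyl)oxy]phenyl}ethynyl)silane
Product: 12 1-ethynyl-4-[(4-methylbenzyl)oxy]benzene
Conditions: K2CO3 (0.2 equiv), MeOH/THF, rt
Reagents that add atoms: none
Why: Methoxide-mediated protodesilylation of the alkynylsilane.

Step 8
Reactants: 12 1-ethynyl-4-[(4-methylbenzyl)oxy]benzene; 4 1-bromo-3,5-bis[(4-methylbenzyl)oxy]benzene
Product: 13 1-({4-[(4-methylbenzyl)oxy]phenyl}ethynyl)-3,5-bis[(4-methylbenzyl)oxy]benzene
Conditions: PdCl2(PhCN)2 (3 mol%), P(t-Bu)3·HBF4 (6 mol%), CuI (2 mol%), i-Pr2NH, dioxane, 40 °C, degassed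
Reagents that add atoms: none
Why: Sonogashira coupling of the terminal alkyne with the aryl bromide gives the unsymmetrical diarylacetylene.

Step 9
Reactants: 7 2-bromo-3,5-bis[(4-methylbenzyl)oxy]benzaldehyde; 13 1-({4-[(4-methylbenzyl)oxy]phenyl}ethynyl)-3,5-bis[(4-methylbenzyl)oxy]benzene
Product: 14 4,6-bis[(4-methylbenzyl)oxy]-2-{3,5-bis[(4-methylbenzyl)oxy]phenyl}-3-{4-[(4-methylbenzyl)oxy]phenyl}-1H-inden-1-one
Conditions: Pd(OAc)2 (5 mol%), NaOAc (4 equiv), n-Bu4NCl (1 equiv), DMF, 100 °C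
Reagents that add atoms: none
Why: Larock indenone annulation, in which zerovalent palladium adds to the C–Br bond, the aryl group is delivered syn to the alkyne carbon bearing the electron-rich 4-alkoxyphenyl ring, and the vinylpalladium adds to the aldehyde and loses hydride by β-hydride elimination, closing the five-membered ring.

Step 10
Reactants: 14 4,6-bis[(4-methylbenzyl)oxy]-2-{3,5-bis[(4-methylbenzyl)oxy]phenyl}-3-{4-[(4-methylbenzyl)oxy]phenyl}-1H-inden-1-one
Product: 16 (R)-5,7-bis[(4-methylbenzyl)oxy]-2-{3,5-bis[(4-methylbenzyl)oxy]phenyl}-1-{4-[(4-methylbenzyl)oxy]phenyl}-1H-inden-3-yl trifluoromethanesulfonate, via silyl enol ether 15 (not isolated)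
Conditions: Cu(OAc)2·H2O (5 mol%), (R)-DTBM-SEGPHOS (5.5 mol%), (EtO)2MeSiH (3 equiv), toluene, 0 °C to rt; evaporate; CsF (2 equiv), PhNTf2 (1.3 equiv), DME, 0 °C to rt
Reagents that add atoms: N-phenylbis(trifluoromethanesulfonimide), O=S(=O)(N(c1ccccc1)S(=O)(=O)C(F)(F)F)C(F)(F)F; diethoxymethylsilane, CCO[SiH](C)OCC (silicon only in intermediate 15)
Why: Proposed new method: a chiral bisphosphine copper hydride adds hydride to one enantiotopic face of C3 of the strongly electrophilic, tetrasubstituted 2,3-diarylindenone (hydrocupration to the O-bound copper enolate, then σ-bond metathesis with the silane to give silyl enol ether 15 and regenerate Cu–H), and fluoride then releases the enolate regiospecifically for O-triflation without a strong base, so the new benzylic stereocentre is not deprotonated; the closest known reactions are the copper hydride catalysed asymmetric 1,4-hydrosilylation of β-aryl cyclic enones and the reductive triflation of enones (L-Selectride/PhNTf2), neither shown for 2,3-diarylindenones.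

Step 11
Reactants: 9 1-bromo-4-[(4-methylbenzyl)oxy]benzene
Product: 18 tributyl{4-[(4-methylbenzyl)oxy]phenyl}stannane, via aryllithium 17 (not isolated)
Conditions: n-BuLi (1.05 equiv), THF, −78 °C; Bu3SnCl, −78 °C to rt
Reagents that add atoms: tributyltin chloride, CCCC[Sn](Cl)(CCCC)CCCC; n-butyllithium, [Li]CCCC (lithium only in intermediate 17)
Why: Bromine–lithium exchange followed by stannylation of the aryllithium.

Step 12
Reactants: 16 (R)-5,7-bis[(4-methylbenzyl)oxy]-2-{3,5-bis[(4-methylbenzyl)oxy]phenyl}-1-{4-[(4-methylbenzyl)oxy]phenyl}-1H-inden-3-yl trifluoromethanesulfonate; 18 tributyl{4-[(4-methylbenzyl)oxy]phenyl}stannane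
Product: 19 (S)-(5,7-bis[(4-methylbenzyl)oxy]-2-{3,5-bis[(4-methylbenzyl)oxy]phenyl}-1-{4-[(4-methylbenzyl)oxy]phenyl}-1H-inden-3-yl){4-[(4-methylbenzyl)oxy]phenyl}methanone
Conditions: Pd(PPh3)4 (5 mol%), LiCl (3 equiv), CO (3 atm), THF, 60 °C, no added base
Reagents that add atoms: carbon monoxide, [C-]#[O+]
Why: Carbonylative Stille coupling (oxidative addition of the vinyl triflate, CO insertion to the acylpalladium, transmetalation from tin, reductive elimination) forms both ketone C–C bonds under base-free conditions, so the acidic C1–H stereocentre is untouched (the descriptor changes from R to S only through CIP priorities).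

Step 13
Reactants: 19 (S)-(5,7-bis[(4-methylbenzyl)oxy]-2-{3,5-bis[(4-methylbenzyl)oxy]phenyl}-1-{4-[(4-methylbenzyl)oxy]phenyl}-1H-inden-3-yl){4-[(4-methylbenzyl)oxy]phenyl}methanone
Product: 20 [(1R,2R,3R)-2-(3,5-dihydroxyphenyl)-4,6-dihydroxy-3-(4-hydroxyphenyl)-2,3-dihydro-1H-inden-1-yl](4-hydroxyphenyl)methanone
Conditions: H2 (3 atm), 10% Pd/C, THF/EtOAc, rt
Reagents that add atoms: none
Why: Heterogeneous catalytic hydrogenation delivers H2 syn to the tetrasubstituted enone C=C from the face opposite the aryl group on the sp3 carbon, so both new C–H bonds are trans to that aryl and the aroyl and 3,5-dioxyphenyl groups end up cis to it (all-cis, 1R,2R,3R), while the five 4-methylbenzyl ethers are hydrogenolysed under neutral conditions that do not epimerise the ketone α-centre.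

**Compound list**
1 | resorcinol | Oc1cccc(O)c1 | starting material
2 | 1,3-bis[(4-methylbenzyl)oxy]benzene | Cc1ccc(COc2cccc(OCc3ccc(C)cc3)c2)cc1 | intermediate
3 | 2-{3,5-bis[(4-methylbenzyl)oxy]phenyl}-4,4,5,5-tetramethyl-1,3,2-dioxaborolane | Cc1ccc(COc2cc(OCc3ccc(C)cc3)cc(c2)B2OC(C)(C)C(C)(C)O2)cc1 | intermediate
4 | 1-bromo-3,5-bis[(4-methylbenzyl)oxy]benzene | Cc1ccc(COc2cc(Br)cc(OCc3ccc(C)cc3)c2)cc1 | intermediate
5 | {3,5-bis[(4-methylbenzyl)oxy]phenyl}lithium | [Li]c1cc(OCc2ccc(C)cc2)cc(OCc2ccc(C)cc2)c1 | intermediate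
6 | 3,5-bis[(4-methylbenzyl)oxy]benzaldehyde | O=Cc1cc(OCc2ccc(C)cc2)cc(OCc2ccc(C)cc2)c1 | intermediate
7 | 2-bromo-3,5-bis[(4-methylbenzyl)oxy]benzaldehyde | O=Cc1cc(OCc2ccc(C)cc2)cc(OCc2ccc(C)cc2)c1Br | intermediate
8 | 4-bromophenol | Oc1ccc(Br)cc1 | starting material
9 | 1-bromo-4-[(4-methylbenzyl)oxy]benzene | Cc1ccc(COc2ccc(Br)cc2)cc1 | intermediate
10 | ethynyltrimethylsilane | C#C[Si](C)(C)C | starting material
11 | trimethyl({4-[(4-methylbenzyl)oxy]phenyl}ethynyl)silane | Cc1ccc(COc2ccc(cc2)C#C[Si](C)(C)C)cc1 | intermediate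
12 | 1-ethynyl-4-[(4-methylbenzyl)oxy]benzene | Cc1ccc(COc2ccc(cc2)C#C)cc1 | intermediate
13 | 1-({4-[(4-methylbenzyl)oxy]phenyl}ethynyl)-3,5-bis[(4-methylbenzyl)oxy]benzene | Cc1ccc(COc2ccc(cc2)C#Cc2cc(OCc3ccc(C)cc3)cc(OCc3ccc(C)cc3)c2)cc1 | intermediate
14 | 4,6-bis[(4-methylbenzyl)oxy]-2-{3,5-bis[(4-methylbenzyl)oxy]phenyl}-3-{4-[(4-methylbenzyl)oxy]phenyl}-1H-inden-1-one | O=C1C(c2cc(OCc3ccc(C)cc3)cc(OCc3ccc(C)cc3)c2)=C(c2ccc(OCc3ccc(C)cc3)cc2)c2c(OCc3ccc(C)cc3)cc(OCc3ccc(C)cc3)cc21 | intermediate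
15 | (R)-[(5,7-bis[(4-methylbenzyl)oxy]-2-{3,5-bis[(4-methylbenzyl)oxy]phenyl}-1-{4-[(4-methylbenzyl)oxy]phenyl}-1H-inden-3-yl)oxy]diethoxy(methyl)silane | CCO[Si](C)(OCC)OC1=C(c2cc(OCc3ccc(C)cc3)cc(OCc3ccc(C)cc3)c2)[C@H](c2ccc(OCc3ccc(C)cc3)cc2)c2c(OCc3ccc(C)cc3)cc(OCc3ccc(C)cc3)cc21 | intermediate
16 | (R)-5,7-bis[(4-methylbenzyl)oxy]-2-{3,5-bis[(4-methylbenzyl)oxy]phenyl}-1-{4-[(4-methylbenzyl)oxy]phenyl}-1H-inden-3-yl trifluoromethanesulfonate | O=S(=O)(OC1=C(c2cc(OCc3ccc(C)cc3)cc(OCc3ccc(C)cc3)c2)[C@H](c2ccc(OCc3ccc(C)cc3)cc2)c2c(OCc3ccc(C)cc3)cc(OCc3ccc(C)cc3)cc21)C(F)(F)F | intermediate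
17 | {4-[(4-methylbenzyl)oxy]phenyl}lithium | [Li]c1ccc(OCc2ccc(C)cc2)cc1 | intermediate
18 | tributyl{4-[(4-methylbenzyl)oxy]phenyl}stannane | CCCC[Sn](CCCC)(CCCC)c1ccc(OCc2ccc(C)cc2)cc1 | intermediate
19 | (S)-(5,7-bis[(4-methylbenzyl)oxy]-2-{3,5-bis[(4-methylbenzyl)oxy]phenyl}-1-{4-[(4-methylbenzyl)oxy]phenyl}-1H-inden-3-yl){4-[(4-methylbenzyl)oxy]phenyl}methanone | O=C(c1ccc(OCc2ccc(C)cc2)cc1)C1=C(c2cc(OCc3ccc(C)cc3)cc(OCc3ccc(C)cc3)c2)[C@H](c2ccc(OCc3ccc(C)cc3)cc2)c2c(OCc3ccc(C)cc3)cc(OCc3ccc(C)cc3)cc21 | intermediate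
20 | [(1R,2R,3R)-2-(3,5-dihydroxyphenyl)-4,6-dihydroxy-3-(4-hydroxyphenyl)-2,3-dihydro-1H-inden-1-yl](4-hydroxyphenyl)methanone | O=C(c1ccc(O)cc1)[C@H]1c2cc(O)cc(O)c2[C@@H](c2ccc(O)cc2)[C@H]1c1cc(O)cc(O)c1 | target

**Totals**
Total step count: 13. Longest linear sequence: 8 (steps 1, 2, 3, 4, 9, 10, 12, 13; the branch 5, 6, 7, 8, 9, 10, 12, 13 is equally long).

**Steps most likely to fail, with fallbacks**

Step 10 (proposed new step). The risks are competing 1,2-reduction of the α-aryl enone, low or opposite enantioselectivity (the antipodal ligand would then be used), and partial racemisation during enolate triflation. The fallback uses known chemistry and sets out from 14. Zn dust in AcOH/THF reduces the indenone C=C to the racemic 2,3-diarylindan-1-one F1 (cis/trans mixture). Catalytic DBU equilibrates C2 to the trans isomer, and preparative chiral SFC gives the (2R,3R)-indanone F2. Tf2O with 2,6-di-tert-butyl-4-methylpyridine (CH2Cl2, −78 to 0 °C) then forms the enol triflate without a strong base, and the route is rejoined at 16.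

Step 12. The risks are slow CO insertion or transmetalation at the hindered tetrasubstituted vinylpalladium, direct (non-carbonylative) coupling, and erosion of the acidic stereocentre. The fallback sets out from 16 (and 9). Aryllithium 17, made from 9 as in step 11, is quenched with DMF to give 4-[(4-methylbenzyl)oxy]benzaldehyde F3. A Nozaki–Hiyama–Kishi coupling of 16 with F3 (CrCl2, NiCl2 cat., DMF, rt, neutral) gives the indenyl carbinol F4 as a mixture of carbinol epimers. Dess–Martin periodinane (NaHCO3, CH2Cl2) oxidises it to the enone, and the route is rejoined at 19.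

Step 13. The risks are a sluggish tetrasubstituted alkene that needs forcing conditions, under which the aryl ketone may be over-reduced, and incomplete face selectivity. The fallback sets out from 19 and separates the two tasks. Homogeneous hydrogenation with [Ir(cod)(PCy3)(py)]PF6 (5 mol%, H2 1–4 atm, CH2Cl2) is well suited to tetrasubstituted alkenes, leaves ketone and ethers intact, and still adds anti to the aryl group, giving the all-cis penta(4-methylbenzyl) ether F5. A short hydrogenolysis at 1 atm (Pd/C, H2, EtOAc/THF), now free of the alkene reduction, removes the ethers, and the route is rejoined at 20.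

**Further compounds**
F1 | step 10 | racemic 4,6-bis[(4-methylbenzyl)oxy]-2-{3,5-bis[(4-methylbenzyl)oxy]phenyl}-3-{4-[(4-methylbenzyl)oxy]phenyl}indan-1-one (cis/trans mixture) | O=C1C(c2cc(OCc3ccc(C)cc3)cc(OCc3ccc(C)cc3)c2)C(c2ccc(OCc3ccc(C)cc3)cc2)c2c(OCc3ccc(C)cc3)cc(OCc3ccc(C)cc3)cc21
F2 | step 10 | (2R,3R)-4,6-bis[(4-methylbenzyl)oxy]-2-{3,5-bis[(4-methylbenzyl)oxy]phenyl}-3-{4-[(4-methylbenzyl)oxy]phenyl}indan-1-one | O=C1[C@@H](c2cc(OCc3ccc(C)cc3)cc(OCc3ccc(C)cc3)c2)[C@H](c2ccc(OCc3ccc(C)cc3)cc2)c2c(OCc3ccc(C)cc3)cc(OCc3ccc(C)cc3)cc21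
F3 | step 12 | 4-[(4-methylbenzyl)oxy]benzaldehyde | Cc1ccc(COc2ccc(C=O)cc2)cc1
F4 | step 12 | [(1S)-5,7-bis[(4-methylbenzyl)oxy]-2-{3,5-bis[(4-methylbenzyl)oxy]phenyl}-1-{4-[(4-methylbenzyl)oxy]phenyl}-1H-inden-3-yl]{4-[(4-methylbenzyl)oxy]phenyl}methanol (carbinol epimers) | OC(c1ccc(OCc2ccc(C)cc2)cc1)C1=C(c2cc(OCc3ccc(C)cc3)cc(OCc3ccc(C)cc3)c2)[C@H](c2ccc(OCc3ccc(C)cc3)cc2)c2c(OCc3ccc(C)cc3)cc(OCc3ccc(C)cc3)cc21
F5 | step 13 | [(1R,2R,3R)-4,6-bis[(4-methylbenzyl)oxy]-2-{3,5-bis[(4-methylbenzyl)oxy]phenyl}-3-{4-[(4-methylbenzyl)oxy]phenyl}-2,3-dihydro-1H-inden-1-yl]{4-[(4-methylbenzyl)oxy]phenyl}methanone | O=C(c1ccc(OCc2ccc(C)cc2)cc1)[C@H]1c2cc(OCc3ccc(C)cc3)cc(OCc3ccc(C)cc3)c2[C@@H](c2ccc(OCc3ccc(C)cc3)cc2)[C@H]1c1cc(OCc2ccc(C)cc2)cc(OCc2ccc(C)cc2)c1
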